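The bond to be made joins C8 of ring A to C3 of the butenolide, and the route uses the C7 oxygen, which sits ortho to C8, to make it. That oxygen serves as a traceless tether: an aromatic Claisen rearrangement of a 7-O-(1,1-dimethylallyl) ether whose alkene terminus carries an ester breaks O7–CMe2 and forms C8–C(α) in one operation. The shift is steered to C8 by the higher double-bond character of C7–C8 in the chromone-fused ring A. The precursor is a γ-aryloxy enoate with no butenolide ring. The CMe2 carbon freed as an alkene terminus is afterwards recaptured by the carboxyl oxygen (iodolactonisation, then loss of HI) to close the lactone.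

Key step: step 3

Remark: the target has no stereocentre. The stereocentres that appear in 6–9 are formed racemic and disappear in step 4. Compounds 1, 2 and 4 are taken as commercial.

Step 1
Reactants: 1 7-hydroxy-2-phenyl-4H-chromen-4-one (7-hydroxyflavone); 2 2-bromo-2-methylpropanal
Product: 3 2-methyl-2-[(4-oxo-2-phenyl-4H-chromen-7-yl)oxy]propanal
Conditions: K2CO3, DMF, 0 °C → rt
Reagents that add atoms: none
Why: Williamson-type O-alkylation in which the acidic 7-phenoxide displaces bromide at the carbonyl-activated tertiary carbon of the non-enolisable α-bromo aldehyde, a known entry to the aryl 1-formyl-1-methylethyl ethers used for reverse-prenyl ether synthesis.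

Step 2
Reactants: 3 2-methyl-2-[(4-oxo-2-phenyl-4H-chromen-7-yl)oxy]propanal; 4 tert-butyl (triphenylphosphoranylidene)acetate
Product: 5 tert-butyl (2E)-4-methyl-4-[(4-oxo-2-phenyl-4H-chromen-7-yl)oxy]pent-2-enoate
Conditions: toluene, 60 °C
Reagents that add atoms: none
Why: Wittig olefination with a stabilised ylide, which should give the (E)-enoate through reversible oxaphosphetane formation, runs on the hindered but non-enolisable aldehyde below the temperature at which the aryl ether rearranges and leaves the chromone carbonyl untouched.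

Step 3
Reactants: 5 tert-butyl (2E)-4-methyl-4-[(4-oxo-2-phenyl-4H-chromen-7-yl)oxy]pent-2-enoate
Product: 8 tert-butyl 2-(7-methoxy-4-oxo-2-phenyl-4H-chromen-8-yl)-4-methylpent-3-enoate (racemic), via ortho-dienone 6 (not isolated), via free phenol 7 (not isolated)
Conditions: DMF (degassed), 140 °C; then cool to 0 °C, K2CO3, MeI, 0 °C → rt
Reagents that add atoms: iodomethane (MeI), CI
Why: Aromatic Claisen rearrangement: a concerted, suprafacial [3,3] sigmatropic shift through a chair-like six-membered transition state breaks the O7–CMe2 bond of 5 while C8 bonds to the ester-bearing alkene carbon, giving dienone 6, which enolises to phenol 7 and is capped in the same flask by Williamson methylation. The closest known reaction type is the thermal rearrangement of aryl 1,1-dimethylallyl (reverse-prenyl) ethers to ortho-prenyl phenols, helped here by the gem-dimethyl group and the good 7-oxychromone leaving group. No ring of the product is closed; the only ring is the cyclic transition state. The new stereocentre alpha to the ester is not controlled (achiral substrate, racemic product) and is erased in step 4. The step needs migration to C8 and not to C6, which the higher double-bond character of C7–C8 in the chromone-fused ring A should secure (C8 lies between O7 and O1), and the (E)-geometry keeps the ester equatorial in the chair. Immediate O-methylation should keep the free phenol from lactonising onto the ester or adding to the new alkene.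

Step 4
Reactants: 8 tert-butyl 2-(7-methoxy-4-oxo-2-phenyl-4H-chromen-8-yl)-4-methylpent-3-enoate (racemic)
Product: 10 8-(5,5-dimethyl-2-oxo-2,5-dihydrofuran-3-yl)-7-methoxy-2-phenyl-4H-chromen-4-one, via iodolactone 9 (not isolated)
Conditions: I2, NaHCO3, MeCN, 0 °C → rt (dark); aq. Na2S2O3 wash; then DBU, THF, 0 °C → rt
Reagents that add atoms: none
Why: Dealkylative iodolactonisation of a β,γ-unsaturated ester, in which the iodonium ion is opened at the tertiary CMe2 carbon by the ester carbonyl oxygen and the oxocarbenium ion sheds isobutene irreversibly (the reason for the tert-butyl ester) to give β-iodo-γ-lactone 9, from which DBU removes HI by an E1cB path through the acidic aryl-substituted α-position, the only possible direction, so that the racemic stereocentres vanish in the conjugated butenolide.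

Compound list
1 | 7-hydroxy-2-phenyl-4H-chromen-4-one (7-hydroxyflavone) | Oc1ccc2c(=O)cc(-c3ccccc3)oc2c1 | starting material
2 | 2-bromo-2-methylpropanal | CC(C)(Br)C=O | starting material
3 | 2-methyl-2-[(4-oxo-2-phenyl-4H-chromen-7-yl)oxy]propanal | CC(C)(C=O)Oc1ccc2c(=O)cc(-c3ccccc3)oc2c1 | intermediate
4 | tert-butyl (triphenylphosphoranylidene)acetate | CC(C)(C)OC(=O)C=P(c1ccccc1)(c1ccccc1)c1ccccc1 | starting material
5 | tert-butyl (2E)-4-methyl-4-[(4-oxo-2-phenyl-4H-chromen-7-yl)oxy]pent-2-enoate | CC(C)(C)OC(=O)/C=C/C(C)(C)Oc1ccc2c(=O)cc(-c3ccccc3)oc2c1 | intermediate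
6 | tert-butyl 2-(4,7-dioxo-2-phenyl-7,8-dihydro-4H-chromen-8-yl)-4-methylpent-3-enoate (ortho-dienone; racemic diastereomer mixture; not isolated) | O=C1C=CC2=C(OC(c3ccccc3)=CC2=O)C1C(C=C(C)C)C(=O)OC(C)(C)C | intermediate
7 | tert-butyl 2-(7-hydroxy-4-oxo-2-phenyl-4H-chromen-8-yl)-4-methylpent-3-enoate (racemic; not isolated) | CC(C)=CC(C(=O)OC(C)(C)C)c1c(O)ccc2c(=O)cc(-c3ccccc3)oc12 | intermediate
8 | tert-butyl 2-(7-methoxy-4-oxo-2-phenyl-4H-chromen-8-yl)-4-methylpent-3-enoate (racemic) | CC(C)=CC(C(=O)OC(C)(C)C)c1c(OC)ccc2c(=O)cc(-c3ccccc3)oc12 | intermediate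
9 | 8-(4-iodo-5,5-dimethyl-2-oxooxolan-3-yl)-7-methoxy-2-phenyl-4H-chromen-4-one (racemic; relative configuration at C3/C4 of the lactone not controlled; not isolated) | COc1ccc2c(=O)cc(-c3ccccc3)oc2c1C1C(I)C(C)(C)OC1=O | intermediate
10 | 8-(5,5-dimethyl-2-oxo-2,5-dihydrofuran-3-yl)-7-methoxy-2-phenyl-4H-chromen-4-one | COc1ccc2c(=O)cc(-c3ccccc3)oc2c1C1=CC(C)(C)OC1=O | target

Total step count: 4
Longest linear sequence: 4 steps (1 → 3 → 5 → 8 → 10)

Steps most likely to fail

Step 3 (key step). Heterolysis of the tertiary aryl ether, with loss of the phenol by elimination to a dienoate, may outrun the sigmatropic shift, which is slowed by the ester on the allyl terminus. Part of the material may also migrate to C6, and base-induced shift of the new double bond into conjugation may occur during the methylation. Fallback, setting out from compound 1 and coming back at compound 10: the C8–C bond is made by cross-coupling instead of rearrangement.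
- Iodination of 1 with N-iodosuccinimide (DMF, rt) should give 7-hydroxy-8-iodo-2-phenyl-4H-chromen-4-one F1, since C8 is the position ortho to the hydroxyl that electrophiles attack.
- Methylation (MeI, K2CO3, acetone) should give 8-iodo-7-methoxy-2-phenyl-4H-chromen-4-one F2.
- Separately, Pd(PPh3)4-catalysed syn-hydrostannation of commercial methyl 4-hydroxy-4-methylpent-2-ynoate with Bu3SnH (THF, rt) places tin alpha to the ester and should give methyl (2E)-4-hydroxy-4-methyl-2-(tributylstannyl)pent-2-enoate F3. This lactonises (cat. TsOH) to 5,5-dimethyl-3-(tributylstannyl)furan-2(5H)-one F4.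
- Stille coupling of F2 with F4 (Pd(PPh3)4, CuI, DMF, 60 °C) should deliver 10 directly.

Step 1. Dehydrobromination of the bromo aldehyde followed by conjugate addition of the phenoxide would place the ether on the wrong carbon, and substitution at the tertiary centre may be slow for this weakly nucleophilic phenoxide. Fallback, setting out from compound 1 and coming back at compound 3: the tertiary ether is built by propargylation and the aldehyde is then unmasked.
- Alkylation of 1 with 3-chloro-3-methylbut-1-yne (K2CO3, KI, CuI cat., acetone, reflux) should give 7-[(2-methylbut-3-yn-2-yl)oxy]-2-phenyl-4H-chromen-4-one F5.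
- Semi-hydrogenation (H2, Lindlar catalyst: Pd/CaCO3 poisoned with Pb(OAc)2, quinoline, EtOAc, rt) should give 7-[(2-methylbut-3-en-2-yl)oxy]-2-phenyl-4H-chromen-4-one F6.
- Lemieux–Johnson cleavage of the vinyl group (OsO4 cat., NaIO4, 2,6-lutidine, dioxane/H2O, rt) should pass through 7-[(3,4-dihydroxy-2-methylbutan-2-yl)oxy]-2-phenyl-4H-chromen-4-one F7 to aldehyde 3.

Step 4. During iodocyclisation the C7 methoxy oxygen may compete for the tertiary cationic centre (six-membered closure with demethylation), closure may stop at the four-membered lactone, or dealkylation of the ester may be incomplete. Fallback, setting out from compound 8 and coming back at compound 10: the oxygen is placed on CMe2 by proton-initiated cyclisation and the double bond is introduced afterwards.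
- CF3CO2H in CH2Cl2 (rt) should protonate the trisubstituted alkene in the Markovnikov sense. The ester carbonyl oxygen captures the tertiary cation and isobutene is lost, giving 8-(5,5-dimethyl-2-oxooxolan-3-yl)-7-methoxy-2-phenyl-4H-chromen-4-one F8.
- Enolate selenenylation (LiN(SiMe3)2, THF, −78 °C; PhSeCl) should give 8-[5,5-dimethyl-2-oxo-3-(phenylselanyl)oxolan-3-yl]-7-methoxy-2-phenyl-4H-chromen-4-one F9.
- Oxidation (H2O2, CH2Cl2, 0 °C) to 8-[5,5-dimethyl-2-oxo-3-(phenylseleninyl)oxolan-3-yl]-7-methoxy-2-phenyl-4H-chromen-4-one F10 should trigger selenoxide syn-elimination, possible only toward C4 of the lactone, to give 10.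

Further compounds
F1 | step 3 | 7-hydroxy-8-iodo-2-phenyl-4H-chromen-4-one | Oc1ccc2c(=O)cc(-c3ccccc3)oc2c1I
F2 | step 3 | 8-iodo-7-methoxy-2-phenyl-4H-chromen-4-one | COc1ccc2c(=O)cc(-c3ccccc3)oc2c1I
F3 | step 3 | methyl (2E)-4-hydroxy-4-methyl-2-(tributylstannyl)pent-2-enoate | COC(=O)/C(=C\C(C)(C)O)[Sn](CCCC)(CCCC)CCCC
F4 | step 3 | 5,5-dimethyl-3-(tributylstannyl)furan-2(5H)-one | CCCC[Sn](CCCC)(CCCC)C1=CC(C)(C)OC1=O
F5 | step 1 | 7-[(2-methylbut-3-yn-2-yl)oxy]-2-phenyl-4H-chromen-4-one | C#CC(C)(C)Oc1ccc2c(=O)cc(-c3ccccc3)oc2c1
F6 | step 1 | 7-[(2-methylbut-3-en-2-yl)oxy]-2-phenyl-4H-chromen-4-one | C=CC(C)(C)Oc1ccc2c(=O)cc(-c3ccccc3)oc2c1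
F7 | step 1 | 7-[(3,4-dihydroxy-2-methylbutan-2-yl)oxy]-2-phenyl-4H-chromen-4-one (racemic) | OCC(O)C(C)(C)Oc1ccc2c(=O)cc(-c3ccccc3)oc2c1
F8 | step 4 | 8-(5,5-dimethyl-2-oxooxolan-3-yl)-7-methoxy-2-phenyl-4H-chromen-4-one (racemic) | COc1ccc2c(=O)cc(-c3ccccc3)oc2c1C1CC(C)(C)OC1=O
F9 | step 4 | 8-[5,5-dimethyl-2-oxo-3-(phenylselanyl)oxolan-3-yl]-7-methoxy-2-phenyl-4H-chromen-4-one (racemic) | COc1ccc2c(=O)cc(-c3ccccc3)oc2c1C1([Se]c3ccccc3)CC(C)(C)OC1=O
F10 | step 4 | 8-[5,5-dimethyl-2-oxo-3-(phenylseleninyl)oxolan-3-yl]-7-methoxy-2-phenyl-4H-chromen-4-one (racemic, epimers at selenium) | COc1ccc2c(=O)cc(-c3ccccc3)oc2c1C1([Se](=O)c3ccccc3)CC(C)(C)OC1=O
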